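The trimer (units T, M and B, both links 4β→6) is disconnected at C4–C4a of unit M. Ring A of unit M is a phloroglucinol ring whose C6 already carries C4 of unit T; with O1 para to C6, the two carbons ortho to O1 are equivalent, so closure can give only the 4→6 pattern. In one operation the key step ionises C4 of unit M, lets the C3 acetate bridge the cation and closes ring C by Friedel–Crafts attack, forming C4–C4a and setting C4 trans to C3. The precursor is an open chain O1–C2–C3(OAc)–C4(OAc) that links the unit T–phloroglucinol adduct (through its para oxygen) to C6 of benzylated epicatechin.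

Key step: step 17

Assumption: the target is read as epicatechin-(4β→6)-epicatechin-(4β→6)-epicatechin (2,3-cis and 3,4-trans in units T and M), which is what the SMILES encodes.

Remark: the key-step precursor and product hold the configuration of the target at C2 and C3 of unit M and at every centre of units T and B, so no configuration needs correcting.

Remark: O4 of the precursor is acetylated as well. A free carbinol beside the C3 acetate would invite 1,2-acyl migration and cannot be carried through an aryllithium addition; the benzylic acetate ionises at the same carbon to the same cation.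

Remark: C8 of unit B carries bromine from step 4 to step 19. It makes the metalation at C6 regiodefined, blocks the other nucleophilic carbon of that ring during the key step, and leaves in the final hydrogenolysis.

Step 1
Reactants: 1 (−)-epicatechin
Product: 2 5,7,3',4'-tetra-O-benzyl-(−)-epicatechin
Conditions: BnBr, K2CO3, DMF, 0 °C → rt
Reagents that add atoms: benzyl bromide, BrCc1ccccc1
Why: Williamson ether synthesis in which carbonate deprotonates only the four phenols, so the secondary C3 hydroxyl stays free and no stereocentre is touched.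

Step 2
Reactants: 2 5,7,3',4'-tetra-O-benzyl-(−)-epicatechin
Product: 3 3,5,7,3',4'-penta-O-benzyl-(−)-epicatechin
Conditions: NaH, BnBr, DMF, 0 °C → rt
Reagents that add atoms: benzyl bromide, BrCc1ccccc1
Why: Williamson etherification of the remaining secondary alcohol through its sodium alkoxide, safe once all phenols are capped.

Step 3
Reactants: 3 3,5,7,3',4'-penta-O-benzyl-(−)-epicatechin
Product: 4 3,5,7,3',4'-penta-O-benzyl-4β-(2-ethoxyethoxy)epicatechin
Conditions: DDQ, 2-ethoxyethanol, CH2Cl2, rt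
Reagents that add atoms: 2-ethoxyethanol, CCOCCO
Why: Benzylic oxidation by hydride abstraction at C4, activated by the 5,7-dioxygenated ring A, with the alcohol trapping the cation trans to the C3 benzyloxy group; this C4 configuration is lost again on ionisation in step 7.

Step 4
Reactants: 3 3,5,7,3',4'-penta-O-benzyl-(−)-epicatechin
Product: 5 8-bromo-3,5,7,3',4'-penta-O-benzyl-(−)-epicatechin
Conditions: N-bromosuccinimide, CH2Cl2, −40 °C → rt
Reagents that add atoms: N-bromosuccinimide, O=C1CCC(=O)N1Br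
Why: Electrophilic aromatic bromination, which takes place at C8 (ortho to O1), the more reactive ring A carbon of benzylated flavan-3-ols.

Step 5
Reactants: 5 8-bromo-3,5,7,3',4'-penta-O-benzyl-(−)-epicatechin
Product: 6 8-bromo-6-iodo-3,5,7,3',4'-penta-O-benzyl-(−)-epicatechin
Conditions: N-iodosuccinimide, CF3CO2H (cat.), MeCN/CH2Cl2, 0 °C → rt
Reagents that add atoms: N-iodosuccinimide, O=C1CCC(=O)N1I
Why: Electrophilic aromatic iodination at C6, the only free carbon of the trioxygenated ring A, which remains more nucleophilic than the catechol ether ring.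

Step 6
Reactants: 7 3,5-bis(benzyloxy)phenol
Product: 8 [3,5-bis(benzyloxy)phenoxy]triisopropylsilane
Conditions: i-Pr3SiCl, imidazole, DMF, rt
Reagents that add atoms: chlorotriisopropylsilane, CC(C)[Si](Cl)(C(C)C)C(C)C
Why: Silyl ether formation puts a bulky, fluoride-labile group on the oxygen that will become O1 of unit M.

Step 7
Reactants: 4 3,5,7,3',4'-penta-O-benzyl-4β-(2-ethoxyethoxy)epicatechin; 8 [3,5-bis(benzyloxy)phenoxy]triisopropylsilane
Product: 9 3,5,7,3',4'-penta-O-benzyl-4β-[2,6-bis(benzyloxy)-4-(triisopropylsilyloxy)phenyl]epicatechin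
Conditions: 8 (3 equiv), Me3SiOTf (cat.), 4 Å MS, CH2Cl2, −78 → −40 °C
Reagents that add atoms: none
Why: Lewis-acid Friedel–Crafts alkylation through the flavan-4-yl cation, in which the arene attacks trans to the C3 benzyloxy group (C4 of unit T set 4β by substrate control) and at the carbon between the two benzyloxy groups, since both carbons beside the silyloxy group are shielded, while excess 8 suppresses self-condensation of 4.

Step 8
Reactants: 9 3,5,7,3',4'-penta-O-benzyl-4β-[2,6-bis(benzyloxy)-4-(triisopropylsilyloxy)phenyl]epicatechin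
Product: 10 3,5,7,3',4'-penta-O-benzyl-4β-[2,6-bis(benzyloxy)-4-hydroxyphenyl]epicatechin
Conditions: n-Bu4NF, AcOH, THF, 0 °C
Reagents that add atoms: none
Why: Fluoride cleavage of an aryl silyl ether, driven by Si–F bond formation and inert toward benzyl ethers.

Step 9
Reactants: 11 3,4-bis(benzyloxy)benzaldehyde
Product: 12 ethyl (Z)-3-[3,4-bis(benzyloxy)phenyl]prop-2-enoate
Conditions: (CF3CH2O)2P(O)CH2CO2Et, KN(SiMe3)2, 18-crown-6, THF, −78 °C
Reagents that add atoms: ethyl [bis(2,2,2-trifluoroethoxy)phosphoryl]acetate, CCOC(=O)CP(=O)(OCC(F)(F)F)OCC(F)(F)F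
Why: Still–Gennari variant of the Horner–Wadsworth–Emmons olefination, in which the electron-poor phosphonate under dissociating conditions gives the Z alkene kinetically.

Step 10
Reactants: 12 ethyl (Z)-3-[3,4-bis(benzyloxy)phenyl]prop-2-enoate
Product: 13 ethyl (2S,3S)-3-[3,4-bis(benzyloxy)phenyl]oxirane-2-carboxylate (cis)
Conditions: [(S,S)-N,N'-bis(3,5-di-tert-butylsalicylidene)cyclohexane-1,2-diaminato]MnCl (cat.), 4-phenylpyridine N-oxide, aq. NaOCl (buffered), CH2Cl2, 0 °C
Reagents that add atoms: sodium hypochlorite, [Na+].[O-]Cl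
Why: Jacobsen–Katsuki epoxidation, in which the chiral salen oxo-manganese species delivers oxygen to one face of the cis-cinnamate and sets both epoxide carbons (the S,S catalyst is chosen by analogy with cis-cinnamates, which give the 2R,3R epoxide with the R,R catalyst); any trans epoxide is removed by chromatography.

Step 11
Reactants: 10 3,5,7,3',4'-penta-O-benzyl-4β-[2,6-bis(benzyloxy)-4-hydroxyphenyl]epicatechin; 13 ethyl (2S,3S)-3-[3,4-bis(benzyloxy)phenyl]oxirane-2-carboxylate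
Product: 14 ethyl (2S,3R)-3-[3,4-bis(benzyloxy)phenyl]-2-hydroxy-3-(aryloxy)propanoate (aryl = 3,5-bis(benzyloxy)-4-[penta-O-benzylepicatechin-4β-yl]phenyl)
Conditions: Cs2CO3 (0.3 equiv), DMF, 45 °C
Reagents that add atoms: none
Why: SN2 opening of an aryl epoxide by a phenoxide at the benzylic carbon with inversion (the ester disfavours attack at the α carbon), so the cis epoxide gives the 2,3-cis relationship of epicatechin; C2 of unit M is set here and C3 is carried over from 13.

Step 12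
Reactants: 14 ethyl (2S,3R)-3-[3,4-bis(benzyloxy)phenyl]-2-hydroxy-3-(aryloxy)propanoate
Product: 15 ethyl (2S,3R)-3-[3,4-bis(benzyloxy)phenyl]-2-(tert-butyldimethylsilyloxy)-3-(aryloxy)propanoate
Conditions: t-BuMe2SiOTf, 2,6-lutidine, CH2Cl2, −78 → 0 °C
Reagents that add atoms: tert-butyldimethylsilyl triflate, CC(C)(C)[Si](C)(C)OS(=O)(=O)C(F)(F)F
Why: Silyl ether formation with a silyl triflate and a hindered base protects the α-hydroxyl for the hydride and organolithium steps.

Step 13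
Reactants: 15 ethyl (2S,3R)-3-[3,4-bis(benzyloxy)phenyl]-2-(tert-butyldimethylsilyloxy)-3-(aryloxy)propanoate
Product: 16 (2S,3R)-3-[3,4-bis(benzyloxy)phenyl]-2-(tert-butyldimethylsilyloxy)-3-(aryloxy)propanal
Conditions: i-Bu2AlH, CH2Cl2, −78 °C; aq. potassium sodium tartrate
Reagents that add atoms: none
Why: Partial reduction of an ester, in which the chelated aluminium hemiacetal of the α-silyloxy ester persists at −78 °C and releases the aldehyde only on work-up, without epimerisation.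

Step 14
Reactants: 6 8-bromo-6-iodo-3,5,7,3',4'-penta-O-benzyl-(−)-epicatechin; 16 (2S,3R)-3-[3,4-bis(benzyloxy)phenyl]-2-(tert-butyldimethylsilyloxy)-3-(aryloxy)propanal
Product: 18 carbinol O1–C2H(Ar)–C3H(OSiMe2t-Bu)–C4H(OH)–[C6 of 8-bromo-penta-O-benzylepicatechin] (both C4 epimers), via 6-lithio-8-bromo-penta-O-benzylepicatechin 17 (not isolated)
Conditions: 6, n-BuLi, THF, −78 °C; then 16, −78 °C; aq. NH4Cl
Reagents that add atoms: n-butyllithium, [Li]CCCC (its lithium is held only in 17)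
Why: Iodine–lithium exchange, far faster than bromine–lithium exchange at −78 °C, gives the C6 aryllithium, which undergoes 1,2-addition to the aldehyde; the new carbinol centre (C4 of unit M) may form as either epimer because it is ionised in step 17.

Step 15
Reactants: 18 carbinol with C3 silyl ether (both C4 epimers)
Product: 19 C3,C4-diol of the open chain (both C4 epimers)
Conditions: n-Bu4NF, AcOH, THF, 0 °C → rt
Reagents that add atoms: none
Why: Fluoride cleavage of the silyl ether, buffered with acetic acid so that no alkoxide builds up beside the β-aryloxy group.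

Step 16
Reactants: 19 C3,C4-diol of the open chain
Product: 20 C3,C4-diacetate of the open chain (key-step precursor; both C4 epimers)
Conditions: Ac2O, pyridine, DMAP (cat.), CH2Cl2, 0 °C → rt
Reagents that add atoms: acetic anhydride, CC(=O)OC(C)=O
Why: DMAP-catalysed acylation of both hydroxyls installs the benzylic leaving group at C4 and the participating acetate at C3.

Step 17
Reactants: 20 C3,C4-diacetate of the open chain
Product: 22 tetradeca-O-benzyl 3-O-acetyl(unit M) 8-bromo(unit B) epicatechin-(4β→6)-epicatechin-(4β→6)-epicatechin, via trans-2-methyl-1,3-dioxolan-2-ylium triflate 21 (not isolated)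
Conditions: Me3SiOTf (0.3 equiv), 4 Å MS, CH2Cl2 (0.005 M), −78 → −40 °C; then Et3N
Reagents that add atoms: none
Why: The silyl triflate abstracts the C4 acetate, which is benzylic to the 2,4,6-trioxygenated ring A of unit B, so both C4 epimers of 20 give one cation; the carbonyl oxygen of the C3 acetate closes it to the dioxolanylium ion 21, which equilibrates through the open cation to the 4,5-trans isomer. The closest known reaction type is the acid-mediated intramolecular Friedel–Crafts alkylation of 3-aryloxy-1-arylpropan-1-ols or their esters to 4-arylchromans, here with neighbouring-group participation by a vicinal acetate as in Lewis-acid activation of flavan-3,4-diol diacetates. Ring C of unit M closes as a six-membered ring by 6-exo-tet opening of the C4–O bond of 21 by the arene carbon ortho to O1 (6-endo with respect to the aromatic π bond), followed by rearomatisation. The new stereocentre C4 of unit M is controlled by backside attack on the trans ion: inversion at C4, with C2 and C3 untouched, places ring A of unit B trans to the C3 acetate (4β). The step needs site selectivity on ring A of unit M, secured because the two carbons ortho to O1 are equivalent once C6 carries C4 of unit T. It also needs ionisation at C4 in preference to the C2 benzylic ether and to intermolecular alkylation, secured by the two ortho benzyloxy groups and the para ring oxygen of unit B, by high dilution and by the bromine at C8 of unit B.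

Step 18
Reactants: 22 tetradeca-O-benzyl 3-O-acetyl(unit M) 8-bromo(unit B) trimer
Product: 23 tetradeca-O-benzyl 8-bromo(unit B) epicatechin-(4β→6)-epicatechin-(4β→6)-epicatechin (free 3-OH in unit M)
Conditions: NaOMe (cat.), MeOH/THF, rt
Reagents that add atoms: none
Why: Zemplén transesterification of the secondary acetate, to which benzyl ethers, the aryl bromide and the interflavan bonds are inert.

Step 19
Reactants: 23 tetradeca-O-benzyl 8-bromo(unit B) trimer
Product: 24 epicatechin-(4β→6)-epicatechin-(4β→6)-epicatechin (CNP0163146.2)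
Conditions: H2 (1 atm), Pd(OH)2/C, Et3N, THF/MeOH/H2O, rt
Reagents that add atoms: none
Why: Heterogeneous hydrogenolysis should cleave the fourteen benzyl ethers and the aryl C–Br bond, with triethylamine trapping HBr so that the acid-labile interflavan bonds survive and no stereocentre is affected.

Compound list

1 | (−)-epicatechin, (2R,3R) | Oc1cc(O)c2c(c1)O[C@H](c1ccc(O)c(O)c1)[C@H](O)C2 | starting material
2 | 5,7,3',4'-tetra-O-benzyl-(−)-epicatechin (3-OH free) | C(c1ccccc1)Oc1cc(OCc2ccccc2)c2c(c1)O[C@H](c1ccc(OCc3ccccc3)c(OCc3ccccc3)c1)[C@H](O)C2 | intermediate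
3 | 3,5,7,3',4'-penta-O-benzyl-(−)-epicatechin | C(c1ccccc1)Oc1cc(OCc2ccccc2)c2c(c1)O[C@H](c1ccc(OCc3ccccc3)c(OCc3ccccc3)c1)[C@H](OCc1ccccc1)C2 | intermediate
4 | 3,5,7,3',4'-penta-O-benzyl-4β-(2-ethoxyethoxy)epicatechin (C4 ether trans to the C3 benzyloxy group) | C(c1ccccc1)Oc1cc(OCc2ccccc2)c2c(c1)O[C@H](c1ccc(OCc3ccccc3)c(OCc3ccccc3)c1)[C@H](OCc1ccccc1)[C@H]2OCCOCC | intermediate
5 | 8-bromo-3,5,7,3',4'-penta-O-benzyl-(−)-epicatechin | C(c1ccccc1)Oc1cc(OCc2ccccc2)c2c(c1Br)O[C@H](c1ccc(OCc3ccccc3)c(OCc3ccccc3)c1)[C@H](OCc1ccccc1)C2 | intermediate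
6 | 8-bromo-6-iodo-3,5,7,3',4'-penta-O-benzyl-(−)-epicatechin | C(c1ccccc1)Oc1c(I)c(OCc2ccccc2)c2c(c1Br)O[C@H](c1ccc(OCc3ccccc3)c(OCc3ccccc3)c1)[C@H](OCc1ccccc1)C2 | intermediate
7 | 3,5-bis(benzyloxy)phenol | Oc1cc(OCc2ccccc2)cc(OCc2ccccc2)c1 | starting material
8 | [3,5-bis(benzyloxy)phenoxy]triisopropylsilane | CC(C)[Si](C(C)C)(C(C)C)Oc1cc(OCc2ccccc2)cc(OCc2ccccc2)c1 | intermediate
9 | 3,5,7,3',4'-penta-O-benzyl-4β-[2,6-bis(benzyloxy)-4-(triisopropylsilyloxy)phenyl]epicatechin | C(c1ccccc1)Oc1cc(OCc2ccccc2)c2c(c1)O[C@H](c1ccc(OCc3ccccc3)c(OCc3ccccc3)c1)[C@H](OCc1ccccc1)[C@H]2c1c(OCc2ccccc2)cc(O[Si](C(C)C)(C(C)C)C(C)C)cc1OCc1ccccc1 | intermediate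
10 | 3,5,7,3',4'-penta-O-benzyl-4β-[2,6-bis(benzyloxy)-4-hydroxyphenyl]epicatechin | C(c1ccccc1)Oc1cc(OCc2ccccc2)c2c(c1)O[C@H](c1ccc(OCc3ccccc3)c(OCc3ccccc3)c1)[C@H](OCc1ccccc1)[C@H]2c1c(OCc2ccccc2)cc(O)cc1OCc1ccccc1 | intermediate
11 | 3,4-bis(benzyloxy)benzaldehyde | O=Cc1ccc(OCc2ccccc2)c(OCc2ccccc2)c1 | starting material
12 | ethyl (Z)-3-[3,4-bis(benzyloxy)phenyl]prop-2-enoate | CCOC(=O)/C=C\c1ccc(OCc2ccccc2)c(OCc2ccccc2)c1 | intermediate
13 | ethyl (2S,3S)-3-[3,4-bis(benzyloxy)phenyl]oxirane-2-carboxylate (cis-glycidate) | CCOC(=O)[C@H]1O[C@H]1c1ccc(OCc2ccccc2)c(OCc2ccccc2)c1 | intermediate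
14 | ethyl (2S,3R)-3-[3,4-bis(benzyloxy)phenyl]-2-hydroxy-3-(aryloxy)propanoate, aryl = 3,5-bis(benzyloxy)-4-[penta-O-benzylepicatechin-4β-yl]phenyl | C(c1ccccc1)Oc1cc(OCc2ccccc2)c2c(c1)O[C@H](c1ccc(OCc3ccccc3)c(OCc3ccccc3)c1)[C@H](OCc1ccccc1)[C@H]2c1c(OCc2ccccc2)cc(O[C@H](c2ccc(OCc3ccccc3)c(OCc3ccccc3)c2)[C@H](O)C(=O)OCC)cc1OCc1ccccc1 | intermediate
15 | 2-O-tert-butyldimethylsilyl ether of 14 | C(c1ccccc1)Oc1cc(OCc2ccccc2)c2c(c1)O[C@H](c1ccc(OCc3ccccc3)c(OCc3ccccc3)c1)[C@H](OCc1ccccc1)[C@H]2c1c(OCc2ccccc2)cc(O[C@H](c2ccc(OCc3ccccc3)c(OCc3ccccc3)c2)[C@H](O[Si](C)(C)C(C)(C)C)C(=O)OCC)cc1OCc1ccccc1 | intermediate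
16 | (2S,3R)-3-[3,4-bis(benzyloxy)phenyl]-2-(tert-butyldimethylsilyloxy)-3-(aryloxy)propanal (aryl as in 14) | C(c1ccccc1)Oc1cc(OCc2ccccc2)c2c(c1)O[C@H](c1ccc(OCc3ccccc3)c(OCc3ccccc3)c1)[C@H](OCc1ccccc1)[C@H]2c1c(OCc2ccccc2)cc(O[C@H](c2ccc(OCc3ccccc3)c(OCc3ccccc3)c2)[C@H](O[Si](C)(C)C(C)(C)C)C=O)cc1OCc1ccccc1 | intermediate
17 | 8-bromo-6-lithio-3,5,7,3',4'-penta-O-benzylepicatechin | C(c1ccccc1)Oc1c([Li])c(OCc2ccccc2)c2c(c1Br)O[C@H](c1ccc(OCc3ccccc3)c(OCc3ccccc3)c1)[C@H](OCc1ccccc1)C2 | intermediate (not isolated)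
18 | open-chain carbinol: aryl ether O1–C2H(3,4-dibenzyloxyphenyl)–C3H(OSiMe2t-Bu)–C4H(OH) bonded at C4 to C6 of 8-bromo-penta-O-benzylepicatechin; C2 and C3 as in 14, both C4 epimers | C(c1ccccc1)Oc1cc(OCc2ccccc2)c2c(c1)O[C@H](c1ccc(OCc3ccccc3)c(OCc3ccccc3)c1)[C@H](OCc1ccccc1)[C@H]2c1c(OCc2ccccc2)cc(O[C@H](c2ccc(OCc3ccccc3)c(OCc3ccccc3)c2)[C@H](O[Si](C)(C)C(C)(C)C)C(O)c2c(OCc3ccccc3)c(Br)c3c(c2OCc2ccccc2)C[C@@H](OCc2ccccc2)[C@@H](c2ccc(OCc4ccccc4)c(OCc4ccccc4)c2)O3)cc1OCc1ccccc1 | intermediate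
19 | C3,C4-diol corresponding to 18 (both C4 epimers) | C(c1ccccc1)Oc1cc(OCc2ccccc2)c2c(c1)O[C@H](c1ccc(OCc3ccccc3)c(OCc3ccccc3)c1)[C@H](OCc1ccccc1)[C@H]2c1c(OCc2ccccc2)cc(O[C@H](c2ccc(OCc3ccccc3)c(OCc3ccccc3)c2)[C@H](O)C(O)c2c(OCc3ccccc3)c(Br)c3c(c2OCc2ccccc2)C[C@@H](OCc2ccccc2)[C@@H](c2ccc(OCc4ccccc4)c(OCc4ccccc4)c2)O3)cc1OCc1ccccc1 | intermediate
20 | C3,C4-diacetate corresponding to 19 (key-step precursor, both C4 epimers) | C(c1ccccc1)Oc1cc(OCc2ccccc2)c2c(c1)O[C@H](c1ccc(OCc3ccccc3)c(OCc3ccccc3)c1)[C@H](OCc1ccccc1)[C@H]2c1c(OCc2ccccc2)cc(O[C@H](c2ccc(OCc3ccccc3)c(OCc3ccccc3)c2)[C@H](OC(C)=O)C(OC(C)=O)c2c(OCc3ccccc3)c(Br)c3c(c2OCc2ccccc2)C[C@@H](OCc2ccccc2)[C@@H](c2ccc(OCc4ccccc4)c(OCc4ccccc4)c2)O3)cc1OCc1ccccc1 | intermediate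
21 | 4,5-trans-2-methyl-1,3-dioxolan-2-ylium triflate spanning C3 and C4 of unit M | C(c1ccccc1)Oc1cc(OCc2ccccc2)c2c(c1)O[C@H](c1ccc(OCc3ccccc3)c(OCc3ccccc3)c1)[C@H](OCc1ccccc1)[C@H]2c1c(OCc2ccccc2)cc(O[C@H](c2ccc(OCc3ccccc3)c(OCc3ccccc3)c2)[C@H](OC(C)=[O+]2)[C@@H]2c2c(OCc3ccccc3)c(Br)c3c(c2OCc2ccccc2)C[C@@H](OCc2ccccc2)[C@@H](c2ccc(OCc4ccccc4)c(OCc4ccccc4)c2)O3)cc1OCc1ccccc1.[O-]S(=O)(=O)C(F)(F)F | intermediate (not isolated)
22 | tetradeca-O-benzyl 3-O-acetyl(unit M) 8-bromo(unit B) epicatechin-(4β→6)-epicatechin-(4β→6)-epicatechin (key-step product) | C(c1ccccc1)Oc1cc(OCc2ccccc2)c2c(c1)O[C@H](c1ccc(OCc3ccccc3)c(OCc3ccccc3)c1)[C@H](OCc1ccccc1)[C@H]2c1c(OCc2ccccc2)cc2c(c1OCc1ccccc1)[C@H](c3c(OCc4ccccc4)c(Br)c4c(c3OCc3ccccc3)C[C@@H](OCc3ccccc3)[C@@H](c3ccc(OCc5ccccc5)c(OCc5ccccc5)c3)O4)[C@@H](OC(C)=O)[C@@H](c3ccc(OCc4ccccc4)c(OCc4ccccc4)c3)O2 | intermediate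
23 | tetradeca-O-benzyl 8-bromo(unit B) trimer with free 3-OH in unit M | C(c1ccccc1)Oc1cc(OCc2ccccc2)c2c(c1)O[C@H](c1ccc(OCc3ccccc3)c(OCc3ccccc3)c1)[C@H](OCc1ccccc1)[C@H]2c1c(OCc2ccccc2)cc2c(c1OCc1ccccc1)[C@H](c3c(OCc4ccccc4)c(Br)c4c(c3OCc3ccccc3)C[C@@H](OCc3ccccc3)[C@@H](c3ccc(OCc5ccccc5)c(OCc5ccccc5)c3)O4)[C@@H](O)[C@@H](c3ccc(OCc4ccccc4)c(OCc4ccccc4)c3)O2 | intermediate
24 | epicatechin-(4β→6)-epicatechin-(4β→6)-epicatechin (CNP0163146.2) | Oc1cc(O)c2c(c1)O[C@H](c1ccc(O)c(O)c1)[C@H](O)[C@H]2c1c(O)cc2c(c1O)[C@H](c1c(O)cc3c(c1O)C[C@@H](O)[C@@H](c1ccc(O)c(O)c1)O3)[C@@H](O)[C@@H](c1ccc(O)c(O)c1)O2 | target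

Total step count: 19.
Longest linear sequence: 14 steps (steps 1, 2, 3, 7, 8 and 11 to 19, from (−)-epicatechin).

Steps most likely to fail

Step 17. The open benzylic cation may be captured before the acetate bridges it, which would give poor facial selectivity at C4 of unit M. It may instead lose the C3 proton to form an enol acetate, or the acid may cleave the existing T–M bond. The fallback gives up the ring closure and forms both interflavan bonds directly by the established Lewis-acid condensation of 4-alkoxyflavans with C8-blocked nucleophiles. It sets out from 5: oxidation with DDQ and 2-ethoxyethanol as in step 3 should give 8-bromo-3,5,7,3',4'-penta-O-benzyl-4β-(2-ethoxyethoxy)epicatechin F1. Condensation of F1 with an excess of 5 (Me3SiOTf, CH2Cl2, −78 °C) can only occur at C6 of 5, trans to the C3 benzyloxy group, and should give the dibromo deca-O-benzyl 4β→6 dimer F2. A second condensation of F1 with excess F2, whose only free ring A carbon is C6 of its upper unit, should give the tribromo pentadeca-O-benzyl trimer F3. Hydrogenolysis of F3 under the conditions of step 19 returns to the route at 24.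

Step 11. The ambident phenoxide of 10 may alkylate on carbon instead of oxygen or attack the ester-bearing epoxide carbon. The electron-rich benzylic C–O bond may ionise so that inversion is not clean, or prolonged base may eliminate the aryloxide from the product. The fallback reverses the order of the two unions. It sets out from 7: the small phenol, used in excess with 13 under milder conditions (Cs2CO3, DMF, rt), should give ethyl (2S,3R)-3-[3,5-bis(benzyloxy)phenoxy]-3-[3,4-bis(benzyloxy)phenyl]-2-hydroxypropanoate F4, which can be purified and checked for diastereomeric purity before unit T is committed. Friedel–Crafts reaction of 4 with F4 (Me3SiOTf, CH2Cl2, −78 °C) at the arene carbon para to the new ether and between the two benzyloxy groups then comes back to the route at 14.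

Step 7. Site selectivity may be poor: attack at a carbon between the silyloxy and a benzyloxy group would give an unsymmetrical adduct, and the later closure would then be misdirected. The fallback removes the question by using a threefold-symmetric nucleophile. It sets out from 4: acid-catalysed condensation with excess phloroglucinol (BF3·OEt2, 1,4-dioxane, rt) should give 3,5,7,3',4'-penta-O-benzyl-4β-(2,4,6-trihydroxyphenyl)epicatechin F5. Silylation of the unhindered para hydroxyl (i-Pr3SiCl, imidazole, DMF, 0 °C; the two ortho hydroxyls are flanked by C4 of the flavan) should give the 4-(triisopropylsilyloxy)-2,6-dihydroxyphenyl adduct F6. Benzylation of the two remaining phenols (BnBr, K2CO3, DMF) comes back to the route at 9.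

Further compounds

F1 | step 17 | 8-bromo-3,5,7,3',4'-penta-O-benzyl-4β-(2-ethoxyethoxy)epicatechin | C(c1ccccc1)Oc1cc(OCc2ccccc2)c2c(c1Br)O[C@H](c1ccc(OCc3ccccc3)c(OCc3ccccc3)c1)[C@H](OCc1ccccc1)[C@H]2OCCOCC
F2 | step 17 | 8,8'-dibromo deca-O-benzyl epicatechin-(4β→6)-epicatechin | C(c1ccccc1)Oc1cc(OCc2ccccc2)c2c(c1Br)O[C@H](c1ccc(OCc3ccccc3)c(OCc3ccccc3)c1)[C@H](OCc1ccccc1)[C@H]2c1c(OCc2ccccc2)c(Br)c2c(c1OCc1ccccc1)C[C@@H](OCc1ccccc1)[C@@H](c1ccc(OCc3ccccc3)c(OCc3ccccc3)c1)O2
F3 | step 17 | tribromo (C8 of each unit) pentadeca-O-benzyl epicatechin-(4β→6)-epicatechin-(4β→6)-epicatechin | C(c1ccccc1)Oc1cc(OCc2ccccc2)c2c(c1Br)O[C@H](c1ccc(OCc3ccccc3)c(OCc3ccccc3)c1)[C@H](OCc1ccccc1)[C@H]2c1c(OCc2ccccc2)c(Br)c2c(c1OCc1ccccc1)[C@H](c3c(OCc4ccccc4)c(Br)c4c(c3OCc3ccccc3)C[C@@H](OCc3ccccc3)[C@@H](c3ccc(OCc5ccccc5)c(OCc5ccccc5)c3)O4)[C@@H](OCc3ccccc3)[C@@H](c3ccc(OCc4ccccc4)c(OCc4ccccc4)c3)O2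
F4 | step 11 | ethyl (2S,3R)-3-[3,5-bis(benzyloxy)phenoxy]-3-[3,4-bis(benzyloxy)phenyl]-2-hydroxypropanoate | c1c(OCc2ccccc2)cc(O[C@H](c2ccc(OCc3ccccc3)c(OCc3ccccc3)c2)[C@H](O)C(=O)OCC)cc1OCc1ccccc1
F5 | step 7 | 3,5,7,3',4'-penta-O-benzyl-4β-(2,4,6-trihydroxyphenyl)epicatechin | C(c1ccccc1)Oc1cc(OCc2ccccc2)c2c(c1)O[C@H](c1ccc(OCc3ccccc3)c(OCc3ccccc3)c1)[C@H](OCc1ccccc1)[C@H]2c1c(O)cc(O)cc1O
F6 | step 7 | 3,5,7,3',4'-penta-O-benzyl-4β-[2,6-dihydroxy-4-(triisopropylsilyloxy)phenyl]epicatechin | C(c1ccccc1)Oc1cc(OCc2ccccc2)c2c(c1)O[C@H](c1ccc(OCc3ccccc3)c(OCc3ccccc3)c1)[C@H](OCc1ccccc1)[C@H]2c1c(O)cc(O[Si](C(C)C)(C(C)C)C(C)C)cc1O
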